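**Plan**

Numbering: C1 furanone C=O, C2=C3 furanone alkene with the ring oxygen joining C3 to C10, C4=C5 (C15 on C4), C6 lactone O–CH, C7, C8 (methacrylate), C9 (senecioate), C10 (methyl), C11=C13, C12 lactone C=O.
Retrosynthesis: the C8 and C9 esters and the C15 silyl ether come off first; then C2–C3 is cut with O10 returned from C3 to an ester; then C4=C5 (metathesis), the O10–C3 ester, C11=C13, C7–C8 (radical conjugate addition) and C10–C1 (acetylide addition).
Enabling feature: the furanone oxygen links C10 to C3, so the nine-membered lactone ring O10–C3–C4–C5–C6–C7–C8–C9–C10 with a C1–C2 acetyl group on C10 already holds every atom of the ten-membered carbocycle C1–C10 and of the furanone C1–C2–C3–O–C10.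
Forward: the dioxolane (C8, C9) is bought; the γ-lactone (C6, C7, C11, C12) is joined to it at C7–C8; the nine-membered lactone is closed at C4=C5; one step then forms C2–C3 and with it the ten-membered carbocycle and the furanone; the esters come last.
Stereochemistry: C9 from L-tartaric acid; C8 by trans-selective radical capture on the dioxolane; C10 by chelation-controlled acetylide addition; C6 from (S)-5-(hydroxymethyl)butenolide; C7 by addition anti to the C6 substituent; Z-C4=C5 by the ring.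

Key step: step 15

Assumption: 1, 7 and 15 are bought as such, and the C10 acetyl group is carried as a silyl-capped ethynyl group until step 13 because a methyl ketone would not survive the enolate chemistry of step 8.

**Route**

Step 1
Reactants: 1 dimethyl (4R,5R)-2,2-dimethyl-1,3-dioxolane-4,5-dicarboxylate
Product: 2 (4R,5R)-5-(methoxycarbonyl)-2,2-dimethyl-1,3-dioxolane-4-carboxylic acid
Conditions: KOH (1.0 equiv), MeOH, 0 °C → rt; then 1 M HCl
Reagents that add atoms: potassium hydroxide, [K+].[OH-]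
Why: Monosaponification of a C2-symmetric diester, in which the carboxylate formed first repels a second hydroxide, so one equivalent of KOH should stop at the half-ester without touching either stereocentre.

Step 2
Reactants: 2 (4R,5R)-5-(methoxycarbonyl)-2,2-dimethyl-1,3-dioxolane-4-carboxylic acid
Product: 4 methyl (4R,5R)-5-acetyl-2,2-dimethyl-1,3-dioxolane-4-carboxylate, via acid chloride 3 (not isolated)
Conditions: (COCl)2, DMF (cat.), CH2Cl2, 0 °C → rt; then Me2CuLi (from MeLi, CuI), Et2O, −78 °C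
Reagents that add atoms: lithium dimethylcuprate, [Li+].C[Cu-]C
Why: Ketone synthesis by acylation of a Gilman cuprate with an acid chloride, which should stop at the methyl ketone because Me2CuLi adds neither to ketones nor to esters at −78 °C; the trans-dioxolane is the stable isomer, so C9 is not at risk.

Step 3
Reactants: 4 methyl (4R,5R)-5-acetyl-2,2-dimethyl-1,3-dioxolane-4-carboxylate
Product: 5 methyl (4R,5R)-5-[(2R)-2-hydroxy-4-(triisopropylsilyl)but-3-yn-2-yl]-2,2-dimethyl-1,3-dioxolane-4-carboxylate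
Conditions: iPr3SiC≡CH, EtMgBr, Et2O, 0 °C → rt; then 4, MgBr2·OEt2, CH2Cl2, −78 °C
Reagents that add atoms: (triisopropylsilyl)acetylene, C#C[Si](C(C)C)(C(C)C)C(C)C
Why: Chelation-controlled Grignard addition (Cram chelate model), in which magnesium should bridge the ketone oxygen and the dioxolane oxygen on C9 so that the acetylide attacks the exposed face of the chelate, anti to C8, and sets C10 as in the target, while the ketone far outpaces the ester at −78 °C.

Step 4
Reactants: 5 methyl (4R,5R)-5-[(2R)-2-hydroxy-4-(triisopropylsilyl)but-3-yn-2-yl]-2,2-dimethyl-1,3-dioxolane-4-carboxylate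
Product: 6 (4R,5R)-5-[(2R)-2-hydroxy-4-(triisopropylsilyl)but-3-yn-2-yl]-2,2-dimethyl-1,3-dioxolane-4-carboxylic acid
Conditions: LiOH, THF/H2O, 0 °C; then 1 M HCl to pH 3
Reagents that add atoms: lithium hydroxide, [Li+].[OH-]
Why: Ester saponification of an activated α-alkoxy methyl ester, with the triisopropylsilyl cap chosen because it withstands aqueous hydroxide.

Step 5
Reactants: 6 (4R,5R)-5-[(2R)-2-hydroxy-4-(triisopropylsilyl)but-3-yn-2-yl]-2,2-dimethyl-1,3-dioxolane-4-carboxylic acid; 7 (5S)-5-(hydroxymethyl)furan-2(5H)-one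
Product: 8 (4S,5S)-5-(hydroxymethyl)-4-{(4S,5R)-5-[(2R)-2-hydroxy-4-(triisopropylsilyl)but-3-yn-2-yl]-2,2-dimethyl-1,3-dioxolan-4-yl}oxolan-2-one
Conditions: 7 (1.5 equiv), [Ir(dF(CF3)ppy)2(dtbbpy)]PF6 (1 mol %), K2HPO4, DMF, blue LEDs, rt
Reagents that add atoms: none
Why: Decarboxylative Giese addition under photoredox catalysis, in which oxidation of the α-alkoxy carboxylate and loss of CO2 give the nucleophilic dioxolan-4-yl radical at C8, which should add to C7 of the butenolide anti to the C6 hydroxymethyl group (trans lactone, C7 set by C6) while bonding anti to the bulky C9 substituent (trans dioxolane, C8 set by C9), and reduction and protonation of the α-lactone radical close the cycle.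

Step 6
Reactants: 8 (4S,5S)-5-(hydroxymethyl)-4-{(4S,5R)-5-[(2R)-2-hydroxy-4-(triisopropylsilyl)but-3-yn-2-yl]-2,2-dimethyl-1,3-dioxolan-4-yl}oxolan-2-one
Product: 9 (2S,3R)-3-{(4S,5R)-5-[(2R)-2-hydroxy-4-(triisopropylsilyl)but-3-yn-2-yl]-2,2-dimethyl-1,3-dioxolan-4-yl}-5-oxooxolane-2-carbaldehyde
Conditions: Dess–Martin periodinane, CH2Cl2, 0 °C → rt
Reagents that add atoms: none
Why: Dess–Martin oxidation of the only primary alcohol under near-neutral conditions, which leaves the tertiary hydroxyl untouched and should not epimerise C6.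

Step 7
Reactants: 9 (2S,3R)-3-{(4S,5R)-5-[(2R)-2-hydroxy-4-(triisopropylsilyl)but-3-yn-2-yl]-2,2-dimethyl-1,3-dioxolan-4-yl}-5-oxooxolane-2-carbaldehyde
Product: 10 (4S,5R)-5-ethenyl-4-{(4S,5R)-5-[(2R)-2-hydroxy-4-(triisopropylsilyl)but-3-yn-2-yl]-2,2-dimethyl-1,3-dioxolan-4-yl}oxolan-2-one
Conditions: Ph3PCH3Br, KN(SiMe3)2, THF, 0 °C; then 9, −78 → 0 °C
Reagents that add atoms: methyltriphenylphosphonium bromide, C[P+](c1ccccc1)(c1ccccc1)c1ccccc1.[Br-]
Why: Wittig methylenation with a non-stabilised ylide at low temperature, a reaction that γ-formyl-γ-butyrolactones undergo without loss of the α-stereocentre, the excess ylide being consumed only by the tertiary hydroxyl proton.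

Step 8
Reactants: 10 (4S,5R)-5-ethenyl-4-{(4S,5R)-5-[(2R)-2-hydroxy-4-(triisopropylsilyl)but-3-yn-2-yl]-2,2-dimethyl-1,3-dioxolan-4-yl}oxolan-2-one
Product: 13 (4S,5R)-5-ethenyl-4-{(4S,5R)-5-[(2R)-2-hydroxy-4-(triisopropylsilyl)but-3-yn-2-yl]-2,2-dimethyl-1,3-dioxolan-4-yl}-3-methylideneoxolan-2-one, via Mannich base 11 (not isolated), via ammonium iodide 12 (not isolated)
Conditions: LiN(iPr)2 (2.2 equiv), THF, −78 °C; CH2=NMe2 I, −78 → 0 °C; then MeI, MeOH, rt; then NaHCO3, H2O/CH2Cl2
Reagents that add atoms: Eschenmoser's salt (N,N-dimethylmethyleneiminium iodide), C=[N+](C)C.[I-]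
Why: α-Methylenation of a lactone by Mannich reaction of its lithium enolate with Eschenmoser's salt followed by quaternisation and Hofmann-type elimination; with the alkyne capped the lactone CH2 is the only carbon acid, one further equivalent of base is taken up by the tertiary hydroxyl, and C11 ends trigonal so its transient configuration does not matter.

Step 9
Reactants: 13 (4S,5R)-5-ethenyl-4-{(4S,5R)-5-[(2R)-2-hydroxy-4-(triisopropylsilyl)but-3-yn-2-yl]-2,2-dimethyl-1,3-dioxolan-4-yl}-3-methylideneoxolan-2-one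
Product: 14 (4S,5R)-5-ethenyl-4-{(4S,5R)-5-[(2R)-2-hydroxybut-3-yn-2-yl]-2,2-dimethyl-1,3-dioxolan-4-yl}-3-methylideneoxolan-2-one
Conditions: Bu4NF, AcOH (1:1), THF, 0 °C → rt
Reagents that add atoms: none
Why: Fluoride-induced protodesilylation of an alkynylsilane, buffered with acetic acid so that neither fluoride nor the tertiary alkoxide adds to the methylene lactone.

Step 10
Reactants: 15 ethyl 2-(hydroxymethyl)prop-2-enoate
Product: 16 ethyl 2-{[(tert-butyldiphenylsilyl)oxy]methyl}prop-2-enoate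
Conditions: tBuPh2SiCl, imidazole, CH2Cl2, 0 °C → rt
Reagents that add atoms: tert-butyl(chloro)diphenylsilane, CC(C)(C)[Si](Cl)(c1ccccc1)c1ccccc1
Why: Silyl ether formation at a primary allylic alcohol, with tert-butyldiphenylsilyl chosen over smaller silyl groups because it must outlast the acidic acetonide cleavage of step 16.

Step 11
Reactants: 16 ethyl 2-{[(tert-butyldiphenylsilyl)oxy]methyl}prop-2-enoate
Product: 17 2-{[(tert-butyldiphenylsilyl)oxy]methyl}prop-2-enoic acid
Conditions: LiOH, THF/H2O, 0 °C; then 1 M HCl to pH 3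
Reagents that add atoms: lithium hydroxide, [Li+].[OH-]
Why: Ester saponification with LiOH at 0 °C, which for 2-(silyloxymethyl)acrylates should be faster than conjugate addition of hydroxide.

Step 12
Reactants: 14 (4S,5R)-5-ethenyl-4-{(4S,5R)-5-[(2R)-2-hydroxybut-3-yn-2-yl]-2,2-dimethyl-1,3-dioxolan-4-yl}-3-methylideneoxolan-2-one; 17 2-{[(tert-butyldiphenylsilyl)oxy]methyl}prop-2-enoic acid
Product: 19 (2R)-2-{(4R,5S)-5-[(2R,3S)-2-ethenyl-4-methylidene-5-oxooxolan-3-yl]-2,2-dimethyl-1,3-dioxolan-4-yl}but-3-yn-2-yl 2-{[(tert-butyldiphenylsilyl)oxy]methyl}prop-2-enoate, via mixed anhydride 18 (not isolated)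
Conditions: 17, 2,4,6-Cl3C6H2COCl, Et3N, toluene, rt; then 14, DMAP, toluene, 60 °C
Reagents that add atoms: none
Why: Yamaguchi esterification, in which the mixed anhydride and DMAP give an acylpyridinium ion reactive enough to acylate the tertiary propargylic alcohol, the only hydroxyl in 14.

Step 13
Reactants: 19 (2R)-2-{(4R,5S)-5-[(2R,3S)-2-ethenyl-4-methylidene-5-oxooxolan-3-yl]-2,2-dimethyl-1,3-dioxolan-4-yl}but-3-yn-2-yl 2-{[(tert-butyldiphenylsilyl)oxy]methyl}prop-2-enoate
Product: 20 (2S)-2-{(4R,5S)-5-[(2R,3S)-2-ethenyl-4-methylidene-5-oxooxolan-3-yl]-2,2-dimethyl-1,3-dioxolan-4-yl}-3-oxobutan-2-yl 2-{[(tert-butyldiphenylsilyl)oxy]methyl}prop-2-enoate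
Conditions: Ph3PAuNTf2 (5 mol %), 1,4-dioxane/H2O (10:1), rt
Reagents that add atoms: water, O
Why: Gold-catalysed Markovnikov hydration of a terminal alkyne, assisted by 5-exo-dig participation of the neighbouring ester carbonyl, should turn the ethynyl group into the C1–C2 acetyl group under neutral conditions and leave the ester on O10.

Step 14
Reactants: 20 (2S)-2-{(4R,5S)-5-[(2R,3S)-2-ethenyl-4-methylidene-5-oxooxolan-3-yl]-2,2-dimethyl-1,3-dioxolan-4-yl}-3-oxobutan-2-yl 2-{[(tert-butyldiphenylsilyl)oxy]methyl}prop-2-enoate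
Product: 21 nine-membered (4Z)-enoate lactone O10–C3 bearing the C10 acetyl group (6,12-olide with C11=C13; 8,9-O-isopropylidene; C15 OSitBuPh2; 6R,7S,8S,9R,10S)
Conditions: second-generation Hoveyda–Grubbs catalyst RuCl2(H2IMes)(=CH-C6H4-2-OiPr) (10 mol %), toluene (1 mM), 80 °C, Ar sparge
Reagents that add atoms: none
Why: Ring-closing metathesis, in which the catalyst should load at the monosubstituted C5 vinyl group and close onto the acrylate CH2; the nine-membered ring allows only the Z (ring-cis) C4=C5 geometry, and the methylene lactone cannot compete because closure onto C11=C13 would give a four-membered ring.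

Step 15
Reactants: 21 nine-membered (4Z)-enoate lactone O10–C3 bearing the C10 acetyl group (6,12-olide with C11=C13; 8,9-O-isopropylidene; C15 OSitBuPh2; 6R,7S,8S,9R,10S)
Product: 24 bridged 3(2H)-furanone germacranolide (O10–C3 bridge; C2=C3; 4Z; 6,12-olide with C11=C13; 8,9-O-isopropylidene; C15 OSitBuPh2; 6R,7S,8S,9R,10S), via bridged hemiketal 22 (not isolated), via hydroxy diketone 23 (not isolated)
Conditions: LiN(SiMe3)2 (2 equiv), THF (5 mM), −78 → −20 °C; AcOH; then TsOH·H2O (cat.), CH2Cl2, rt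
Reagents that add atoms: none
Why: Proposed new method: LiN(SiMe3)2 removes a proton from C2, the only enolisable position of the C10 acetyl group, and the lithium enolate adds through C2 to the lactone carbonyl C3, which the nine-membered ring holds five atoms away, to give the bridged hemiketal alkoxide; this can collapse to the ten-membered β-diketonate by expelling the C10 alkoxide, and on acidification the C10 hydroxyl re-adds to C3 and water is lost to leave the vinylogous ester. The closest known reactions are the base-induced intramolecular Claisen (Dieckmann or Baker–Venkataraman type) acyl transfer of open-chain α-acyloxy methyl ketones and the acid cyclodehydration of α'-hydroxy 1,3-diketones to 3(2H)-furanones; new here is that the ester is a medium-ring lactone, so the acyl transfer is transannular and turns the lactone into a carbocycle. The furanone closes 5-exo-trig (C2 onto C3, later O10 onto C3), and the ten-membered carbocycle is not closed end to end but arises by one-atom ring expansion when the C3–O10 bond of the bicyclic adduct breaks, so no entropically costly macrocyclisation is needed. No stereocentre is created: C10 is quaternary and cannot epimerise, the hemiketal carbon C3 ends trigonal, and the Z-C4=C5 bond is not touched. The step needs C-acylation at C3 to win over conjugate addition of the enolate to C13 of the methylene lactone or to C5 of the enoate and over γ-deprotonation at C6; the five-membered transition state (against eight- and seven-membered ones), kinetic deprotonation of the methyl ketone at −78 °C and high dilution should secure this.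

Step 16
Reactants: 24 bridged 3(2H)-furanone germacranolide (O10–C3 bridge; C2=C3; 4Z; 6,12-olide with C11=C13; 8,9-O-isopropylidene; C15 OSitBuPh2; 6R,7S,8S,9R,10S)
Product: 25 8,9-dihydroxy furanone germacranolide (C15 OSitBuPh2; otherwise as 24)
Conditions: CF3CO2H/H2O (9:1), CH2Cl2, 0 °C
Reagents that add atoms: none
Why: Acid-catalysed acetal hydrolysis, which should cleave the trans-fused dioxolane on the ten-membered ring while the tert-butyldiphenylsilyl ether survives, acid rather than base being used to avoid migration of the lactone from O6 to the freed O8.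

Step 17
Reactants: 25 8,9-dihydroxy furanone germacranolide (C15 OSitBuPh2; otherwise as 24)
Product: 26 8-O-methacryloyl 9-hydroxy furanone germacranolide (C15 OSitBuPh2)
Conditions: methacrylic anhydride (1.1 equiv), Et3N, DMAP (cat.), CH2Cl2, −40 → 0 °C
Reagents that add atoms: methacrylic anhydride, C=C(C)C(=O)OC(=O)C(C)=C
Why: DMAP-catalysed acylation under kinetic control, in which the C8 hydroxyl is the less hindered of the two because the C9 hydroxyl is flanked by the quaternary C10, so one equivalent of anhydride at low temperature should give the 8-monoester.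

Step 18
Reactants: 26 8-O-methacryloyl 9-hydroxy furanone germacranolide (C15 OSitBuPh2)
Product: 27 8-O-methacryloyl 9-O-(3-methylbut-2-enoyl) furanone germacranolide (C15 OSitBuPh2)
Conditions: 3-methylbut-2-enoyl chloride, pyridine, DMAP (cat.), CH2Cl2, 0 °C → rt
Reagents that add atoms: 3-methylbut-2-enoyl chloride, CC(C)=CC(=O)Cl
Why: DMAP-catalysed acylation of the remaining hindered C9 hydroxyl with an acid chloride, with pyridine as the only stoichiometric base so that the senecioyl unit does not deconjugate through a vinylketene.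

Step 19
Reactants: 27 8-O-methacryloyl 9-O-(3-methylbut-2-enoyl) furanone germacranolide (C15 OSitBuPh2)
Product: 28 CNP0239488.2
Conditions: HF·pyridine, pyridine, THF, 0 °C → rt
Reagents that add atoms: none
Why: Fluoride desilylation with pyridine-buffered HF·pyridine, conditions that the two unsaturated esters, the methylene lactone and the furanone should tolerate.

**Compound list**

1 | dimethyl (4R,5R)-2,2-dimethyl-1,3-dioxolane-4,5-dicarboxylate (dimethyl 2,3-O-isopropylidene-L-tartrate) | COC(=O)[C@@H]1OC(C)(C)O[C@H]1C(=O)OC | starting material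
2 | (4R,5R)-5-(methoxycarbonyl)-2,2-dimethyl-1,3-dioxolane-4-carboxylic acid | COC(=O)[C@@H]1OC(C)(C)O[C@H]1C(=O)O | intermediate
3 | methyl (4R,5R)-5-(chlorocarbonyl)-2,2-dimethyl-1,3-dioxolane-4-carboxylate (not isolated) | COC(=O)[C@@H]1OC(C)(C)O[C@H]1C(=O)Cl | intermediate
4 | methyl (4R,5R)-5-acetyl-2,2-dimethyl-1,3-dioxolane-4-carboxylate | COC(=O)[C@@H]1OC(C)(C)O[C@H]1C(C)=O | intermediate
5 | methyl (4R,5R)-5-[(2R)-2-hydroxy-4-(triisopropylsilyl)but-3-yn-2-yl]-2,2-dimethyl-1,3-dioxolane-4-carboxylate | COC(=O)[C@@H]1OC(C)(C)O[C@H]1[C@](C)(O)C#C[Si](C(C)C)(C(C)C)C(C)C | intermediate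
6 | (4R,5R)-5-[(2R)-2-hydroxy-4-(triisopropylsilyl)but-3-yn-2-yl]-2,2-dimethyl-1,3-dioxolane-4-carboxylic acid | OC(=O)[C@@H]1OC(C)(C)O[C@H]1[C@](C)(O)C#C[Si](C(C)C)(C(C)C)C(C)C | intermediate
7 | (5S)-5-(hydroxymethyl)furan-2(5H)-one | OC[C@H]1OC(=O)C=C1 | starting material
8 | (4S,5S)-5-(hydroxymethyl)-4-{(4S,5R)-5-[(2R)-2-hydroxy-4-(triisopropylsilyl)but-3-yn-2-yl]-2,2-dimethyl-1,3-dioxolan-4-yl}oxolan-2-one | OC[C@H]1OC(=O)C[C@@H]1[C@@H]2OC(C)(C)O[C@H]2[C@](C)(O)C#C[Si](C(C)C)(C(C)C)C(C)C | intermediate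
9 | (2S,3R)-3-{(4S,5R)-5-[(2R)-2-hydroxy-4-(triisopropylsilyl)but-3-yn-2-yl]-2,2-dimethyl-1,3-dioxolan-4-yl}-5-oxooxolane-2-carbaldehyde | O=C[C@H]1OC(=O)C[C@@H]1[C@@H]2OC(C)(C)O[C@H]2[C@](C)(O)C#C[Si](C(C)C)(C(C)C)C(C)C | intermediate
10 | (4S,5R)-5-ethenyl-4-{(4S,5R)-5-[(2R)-2-hydroxy-4-(triisopropylsilyl)but-3-yn-2-yl]-2,2-dimethyl-1,3-dioxolan-4-yl}oxolan-2-one | C=C[C@H]1OC(=O)C[C@@H]1[C@@H]2OC(C)(C)O[C@H]2[C@](C)(O)C#C[Si](C(C)C)(C(C)C)C(C)C | intermediate
11 | Mannich base: 10 with a CH2NMe2 group on C11 (C11 epimers; not isolated) | C=C[C@H]1OC(=O)C(CN(C)C)[C@@H]1[C@@H]2OC(C)(C)O[C@H]2[C@](C)(O)C#C[Si](C(C)C)(C(C)C)C(C)C | intermediate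
12 | trimethylammonium iodide of 11 (not isolated) | C=C[C@H]1OC(=O)C(C[N+](C)(C)C)[C@@H]1[C@@H]2OC(C)(C)O[C@H]2[C@](C)(O)C#C[Si](C(C)C)(C(C)C)C(C)C.[I-] | intermediate
13 | (4S,5R)-5-ethenyl-4-{(4S,5R)-5-[(2R)-2-hydroxy-4-(triisopropylsilyl)but-3-yn-2-yl]-2,2-dimethyl-1,3-dioxolan-4-yl}-3-methylideneoxolan-2-one | C=C[C@H]1OC(=O)C(=C)[C@@H]1[C@@H]2OC(C)(C)O[C@H]2[C@](C)(O)C#C[Si](C(C)C)(C(C)C)C(C)C | intermediate
14 | (4S,5R)-5-ethenyl-4-{(4S,5R)-5-[(2R)-2-hydroxybut-3-yn-2-yl]-2,2-dimethyl-1,3-dioxolan-4-yl}-3-methylideneoxolan-2-one | C=C[C@H]1OC(=O)C(=C)[C@@H]1[C@@H]2OC(C)(C)O[C@H]2[C@](C)(O)C#C | intermediate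
15 | ethyl 2-(hydroxymethyl)prop-2-enoate | C=C(CO)C(=O)OCC | starting material
16 | ethyl 2-{[(tert-butyldiphenylsilyl)oxy]methyl}prop-2-enoate | C=C(CO[Si](c1ccccc1)(c1ccccc1)C(C)(C)C)C(=O)OCC | intermediate
17 | 2-{[(tert-butyldiphenylsilyl)oxy]methyl}prop-2-enoic acid | C=C(CO[Si](c1ccccc1)(c1ccccc1)C(C)(C)C)C(=O)O | intermediate
18 | mixed anhydride of 17 with 2,4,6-trichlorobenzoic acid (not isolated) | C=C(CO[Si](c1ccccc1)(c1ccccc1)C(C)(C)C)C(=O)OC(=O)c1c(Cl)cc(Cl)cc1Cl | intermediate
19 | (2R)-2-{(4R,5S)-5-[(2R,3S)-2-ethenyl-4-methylidene-5-oxooxolan-3-yl]-2,2-dimethyl-1,3-dioxolan-4-yl}but-3-yn-2-yl 2-{[(tert-butyldiphenylsilyl)oxy]methyl}prop-2-enoate | C=C[C@H]1OC(=O)C(=C)[C@@H]1[C@@H]2OC(C)(C)O[C@H]2[C@](C)(OC(=O)C(=C)CO[Si](c3ccccc3)(c3ccccc3)C(C)(C)C)C#C | intermediate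
20 | (2S)-2-{(4R,5S)-5-[(2R,3S)-2-ethenyl-4-methylidene-5-oxooxolan-3-yl]-2,2-dimethyl-1,3-dioxolan-4-yl}-3-oxobutan-2-yl 2-{[(tert-butyldiphenylsilyl)oxy]methyl}prop-2-enoate | C=C[C@H]1OC(=O)C(=C)[C@@H]1[C@@H]2OC(C)(C)O[C@H]2[C@](C)(OC(=O)C(=C)CO[Si](c3ccccc3)(c3ccccc3)C(C)(C)C)C(C)=O | intermediate
21 | nine-membered (4Z)-enoate lactone O10–C3 bearing the C10 acetyl group (6,12-olide with C11=C13; 8,9-O-isopropylidene; C15 OSitBuPh2; 6R,7S,8S,9R,10S) | CC(=O)[C@@]1(C)OC(=O)/C(CO[Si](c4ccccc4)(c5ccccc5)C(C)(C)C)=C\[C@H]2OC(=O)C(=C)[C@@H]2[C@@H]3OC(C)(C)O[C@@H]13 | intermediate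
22 | bridged hemiketal: C3 carries OH and O10, C2 is CH2, otherwise as 24 (C3 undefined; not isolated) | CC3(C)O[C@H]1[C@H]2C(=C)C(=O)O[C@@H]2/C=C(/CO[Si](c4ccccc4)(c5ccccc5)C(C)(C)C)C2(O)CC(=O)[C@@](C)(O2)[C@@H]1O3 | intermediate
23 | ten-membered 10-hydroxy-1,3-diketone: C1 and C3 ketones, free C10 hydroxyl, otherwise as 24 (not isolated) | CC3(C)O[C@H]1[C@H]2C(=C)C(=O)O[C@@H]2/C=C(/CO[Si](c4ccccc4)(c5ccccc5)C(C)(C)C)C(=O)CC(=O)[C@@](C)(O)[C@@H]1O3 | intermediate
24 | bridged 3(2H)-furanone germacranolide (O10–C3 bridge; C2=C3; 4Z; 6,12-olide with C11=C13; 8,9-O-isopropylidene; C15 OSitBuPh2; 6R,7S,8S,9R,10S) | CC3(C)O[C@H]1[C@H]2C(=C)C(=O)O[C@@H]2/C=C(/CO[Si](c4ccccc4)(c5ccccc5)C(C)(C)C)C2=CC(=O)[C@@](C)(O2)[C@@H]1O3 | intermediate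
25 | 8,9-dihydroxy furanone germacranolide (C15 OSitBuPh2; otherwise as 24) | O[C@H]1[C@H]2C(=C)C(=O)O[C@@H]2/C=C(/CO[Si](c4ccccc4)(c5ccccc5)C(C)(C)C)C2=CC(=O)[C@@](C)(O2)[C@@H]1O | intermediate
26 | 8-O-methacryloyl 9-hydroxy furanone germacranolide (C15 OSitBuPh2) | C=C(C)C(=O)O[C@H]1[C@H]2C(=C)C(=O)O[C@@H]2/C=C(/CO[Si](c4ccccc4)(c5ccccc5)C(C)(C)C)C2=CC(=O)[C@@](C)(O2)[C@@H]1O | intermediate
27 | 8-O-methacryloyl 9-O-(3-methylbut-2-enoyl) furanone germacranolide (C15 OSitBuPh2) | C=C(C)C(=O)O[C@H]1[C@H]2C(=C)C(=O)O[C@@H]2/C=C(/CO[Si](c4ccccc4)(c5ccccc5)C(C)(C)C)C2=CC(=O)[C@@](C)(O2)[C@@H]1OC(=O)C=C(C)C | intermediate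
28 | CNP0239488.2: (4Z,6R,7S,8S,9R,10S)-15-hydroxy-8-(methacryloyloxy)-9-[(3-methylbut-2-enoyl)oxy]-1-oxo-3,10-epoxygermacra-2,4,11(13)-trien-12,6-olide | C=C(C)C(=O)O[C@H]1[C@H]2C(=C)C(=O)O[C@@H]2/C=C(/CO)C2=CC(=O)[C@@](C)(O2)[C@@H]1OC(=O)C=C(C)C | target

**Step count**

Total: 19 steps (17 in the main line, 2 for acid 17).
Longest linear sequence: 17 steps (steps 1–9 and 12–19).

**Steps most likely to fail**

1. Step 15 (proposed new method). The lithium enolate may be diverted into conjugate addition at C5 or C13, or the lactone may be lost through γ-deprotonation at C6, before C-acylation at C3 takes place. The fallback sets out from keto ester 20, before the nine-membered ring is made. LiN(SiMe3)2 followed by acid should convert this open-chain α-acyloxy methyl ketone into the acyclic 2-alkenyl-3(2H)-furanone diene F1 by the established acyl transfer and cyclodehydration of acyclic substrates. Ring-closing metathesis of F1 at C4=C5 (second-generation Hoveyda–Grubbs catalyst, high dilution) then closes the ten-membered carbocycle and rejoins the route at 24.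

2. Step 14. Intermolecular metathesis at the C5 vinyl group may outpace ring closure, because the alkylidene formed there engages the 1,1-disubstituted, electron-poor acrylate only slowly. The fallback sets out from alkynol 14. It is esterified under the conditions of step 12 with the relay acid F2, the analogue of 17 that carries a pent-4-enyl chain on the acrylate terminus, to give the relay ester F3, which is hydrated as in step 13 to the relay ketone F4. Under the same catalyst the ruthenium should load at the unhindered terminal alkene of the relay chain, expel cyclopentene and so be placed on C4, from where closure onto the C5 vinyl group returns to 21.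

3. Step 3. Facial selectivity may be poor or reversed if magnesium fails to chelate the dioxolane oxygen and the ketone reacts through an open Felkin–Anh arrangement. The fallback sets out from acid 2 by way of acid chloride 3. Acyl Sonogashira coupling of 3 with (triisopropylsilyl)acetylene (PdCl2(PPh3)2, CuI, Et3N) should give the ynone F5, to which MeMgBr is then added. Because methyl and alkynyl now enter in the opposite order, the facial preference that gave the wrong C10 epimer in step 3 should give 5, where the route is rejoined.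

**Further compounds**

F1 | step 15 | acyclic 3(2H)-furanone diene: furanone O10–C3 with C2=C3 formed from 20, C4(=CH2)CH2OSitBuPh2 and C5 vinyl still open | C=C[C@H]1OC(=O)C(=C)[C@@H]1[C@@H]2OC(C)(C)O[C@H]2[C@]3(C)OC(=CC3=O)C(=C)CO[Si](c4ccccc4)(c5ccccc5)C(C)(C)C
F2 | step 14 | (2E)-2-{[(tert-butyldiphenylsilyl)oxy]methyl}octa-2,7-dienoic acid (relay acid) | C=CCCC/C=C(/C(=O)O)CO[Si](c1ccccc1)(c1ccccc1)C(C)(C)C
F3 | step 14 | relay ester: O10 ester of 14 with F2 | C=C[C@H]1OC(=O)C(=C)[C@@H]1[C@@H]2OC(C)(C)O[C@H]2[C@](C)(OC(=O)/C(CO[Si](c3ccccc3)(c4ccccc4)C(C)(C)C)=C/CCCC=C)C#C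
F4 | step 14 | relay ketone: F3 with the ethynyl group hydrated to acetyl | C=C[C@H]1OC(=O)C(=C)[C@@H]1[C@@H]2OC(C)(C)O[C@H]2[C@](C)(OC(=O)/C(CO[Si](c3ccccc3)(c4ccccc4)C(C)(C)C)=C/CCCC=C)C(C)=O
F5 | step 3 | methyl (4R,5R)-2,2-dimethyl-5-[3-(triisopropylsilyl)prop-2-ynoyl]-1,3-dioxolane-4-carboxylate (ynone) | COC(=O)[C@@H]1OC(C)(C)O[C@H]1C(=O)C#C[Si](C(C)C)(C(C)C)C(C)C
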